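**Retrosynthetic overview**
1. Ambrein ⇐ reductive decarboxylation of an α-branched acid ⇐ Ireland–Claisen [3,3] rearrangement of a secondary 2-methylallyl ester. This step forms the C–C bond that joins the two halves and sets the E-trisubstituted alkene.
2. Ester ⇐ (S)-(2,2-dimethyl-6-methylenecyclohexyl)acetic acid + a decalin allylic alcohol.
3. Cyclohexyl acid ⇐ (1R,5R)-(+)-verbenone (1): cuprate addition and enolate alkylation anti to the gem-dimethyl bridge set the lone ring stereocentre; the cyclobutane is then opened and the bridge carbon excised.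
4. Decalin alcohol ⇐ (+)-sclareolide (2), which supplies all four decalin stereocentres: DIBAL, one-carbon Wittig homologation, isopropenyl Grignard.
5. Ring order: no ring is built. The decalin is bought intact, and the monocycle is the six-membered ring of verbenone.

Assumption: (1R,5R)-(+)-verbenone is purchased; if not, it is one allylic oxidation from (1R)-(+)-α-pinene.

**Route**

Step 1
Reactants: 1, (1R,5R)-(+)-verbenone
Product: 3, methyl 2-[(1R,3S,5S)-4,4,6,6-tetramethyl-2-oxobicyclo[3.1.1]heptan-3-yl]acetate (side chain anti to the gem-dimethyl bridge)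
Conditions: Me2CuLi, Et2O, 0 °C; then HMPA (or DMPU), BrCH2CO2Me, −20 °C → rt
Reagents that add atoms: lithium dimethylcuprate, [Li+].C[Cu-]C (adds CH3); methyl bromoacetate, COC(=O)CBr (adds CH2CO2Me)
Why: Tandem cuprate conjugate addition/enolate alkylation; C3 is the only enolisable α-carbon (C1 is a bridgehead) and the electrophile enters on the face opposite the gem-dimethyl bridge, so the future cyclohexyl stereocentre is set by the pinane framework.

Step 2
Reactants: 3
Product: 4, methyl 2-[(1S,3S)-2,2-dimethyl-6-oxo-3-(prop-1-en-2-yl)cyclohexyl]acetate (trans)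
Conditions: TMSCl, NaI, MeCN, 0 °C → rt; then DBU, 50 °C; aq. HCl work-up
Reagents that add atoms: none
Why: TMSI-promoted cleavage of the cyclobutane bond α to the ketone (as in nopinone ring opening) gives the C1 silyl enol ether and a tertiary iodide, and E2 elimination toward methyl gives the isopropenyl group (isopropylidene is disfavoured by A1,3 strain with the adjacent gem-dimethyl). The enol forms away from the new stereocentre, and any epimer is a separable diastereomer at this stage.

Step 3
Reactants: 4
Product: 5, methyl 2-[(1S)-2,2-dimethyl-6-oxocyclohexyl]acetate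
Conditions: O3, MeOH, −78 °C; then FeSO4·7H2O, PhSH, −78 °C → rt
Reagents that add atoms: none
Why: Hydrodealkenylation (ozonolysis to the α-methoxy hydroperoxide, Fe(II)-induced alkoxyl-radical β-scission, H-transfer from PhSH) replaces the isopropenyl group by H under neutral conditions that leave the α-stereocentre intact.

Step 4
Reactants: 5
Product: 6, methyl 2-[(1S)-2,2-dimethyl-6-methylidenecyclohexyl]acetate
Conditions: Zn, CH2Br2, TiCl4, THF–CH2Cl2, 0 °C → rt
Reagents that add atoms: dibromomethane, BrCBr (adds CH2)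
Why: Takai–Lombardo methylenation is selective for the ketone over the ester and is non-basic, so the α-stereocentre is not epimerised.

Step 5
Reactants: 6
Product: 7, 2-[(1S)-2,2-dimethyl-6-methylidenecyclohexyl]acetic acid
Conditions: LiOH, THF/MeOH/H2O, 40 °C
Reagents that add atoms: lithium hydroxide/water, [Li+].[OH-] (adds O)
Why: Saponification; the stereocentre is β to the carboxyl and the exocyclic alkene is stable to aqueous base.

Step 6
Reactants: 2, (+)-sclareolide
Product: 8, sclareolide lactol (3a,6,6,9a-tetramethyldodecahydronaphtho[2,1-b]furan-2-ol, anomer mixture)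
Conditions: DIBAL-H, CH2Cl2, −78 °C
Reagents that add atoms: none
Why: Partial reduction of the γ-lactone stops at the lactol; no stereocentre is touched.

Step 7
Reactants: 8
Product: 9, (1R,2R,4aS,8aS)-1-(3-methoxyprop-2-en-1-yl)-2,5,5,8a-tetramethyldecahydronaphthalen-2-ol (E/Z mixture)
Conditions: MeOCH2PPh3Cl, KOtBu (3 equiv), THF, 0 °C → rt
Reagents that add atoms: (methoxymethyl)triphenylphosphonium chloride, COC[P+](c1ccccc1)(c1ccccc1)c1ccccc1.[Cl-] (adds CH–OMe)
Why: Wittig methoxymethylenation of the open hydroxy-aldehyde form of the lactol adds the one carbon needed in the chain.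

Step 8
Reactants: 9
Product: 10, homologous δ-lactol (8,13-epoxy-14,15,16-trinorlabdan-13-ol, the lactol of ambreinolide; anomer mixture)
Conditions: 1 M HCl, THF, rt
Reagents that add atoms: water, O (adds O)
Why: Enol ether hydrolysis gives the aldehyde, which is trapped by the tertiary hydroxyl as the six-membered lactol; mild acid avoids dehydration.

Step 9
Reactants: 10
Product: 11, (1R,2R,4aS,8aS)-1-(3-hydroxy-4-methylpent-4-en-1-yl)-2,5,5,8a-tetramethyldecahydronaphthalen-2-ol (about 1:1 at the new carbinol)
Conditions: isopropenylmagnesium bromide (4 equiv), THF, 0 °C → rt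
Reagents that add atoms: isopropenylmagnesium bromide, CC(=C)[Mg]Br (adds C3H5)
Why: Grignard addition to the ring-opened aldehyde tautomer; the carbinol configuration is irrelevant because this carbon becomes sp2 in step 11.

Step 10
Reactants: 11 and 7
Product: 12, 5-[(1R,2R,4aS,8aS)-2-hydroxy-2,5,5,8a-tetramethyldecahydronaphthalen-1-yl]-2-methylpent-1-en-3-yl 2-[(1S)-2,2-dimethyl-6-methylidenecyclohexyl]acetate
Conditions: EDC·HCl, DMAP, CH2Cl2, rt
Reagents that add atoms: none
Why: Steglich esterification acylates the secondary allylic alcohol; the hindered tertiary alcohol does not react.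

Step 11
Reactants: 12
Product: 13, (E)-2-[(1S)-2,2-dimethyl-6-methylidenecyclohexyl]-7-[(1R,2R,4aS,8aS)-2-hydroxy-2,5,5,8a-tetramethyldecahydronaphthalen-1-yl]-4-methylhept-4-enoic acid (mixture at C2)
Conditions: LDA (3 equiv), TMSCl, THF, −78 °C → 60 °C; aq. HCl work-up
Reagents that add atoms: none
Why: Ireland–Claisen [3,3]-sigmatropic rearrangement of the silyl ketene acetal through a chair transition state with the carbinol substituent pseudo-equatorial forms the linking C–C bond and the E-trisubstituted alkene; the new α-stereocentre is erased in step 12.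

Step 12
Reactants: 13
Product: 14, (+)-ambrein
Conditions: N-hydroxypyridine-2-thione, DCC, DMAP, CH2Cl2, dark; then t-BuSH, hν (W lamp), rt
Reagents that add atoms: none
Why: Barton reductive decarboxylation; the secondary radical is trapped by the thiol faster than it can rearrange, leaving CH2 and both alkenes and the tertiary alcohol untouched.

**Compound list**
1 | (1R,5R)-(+)-verbenone | CC1=CC(=O)[C@@H]2C[C@H]1C2(C)C | starting material
2 | (+)-sclareolide (3aR,5aS,9aS,9bR) | O=C1C[C@@H]2[C@@]3(C)CCCC(C)(C)[C@@H]3CC[C@@]2(C)O1 | starting material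
3 | methyl 2-[(1R,3S,5S)-4,4,6,6-tetramethyl-2-oxobicyclo[3.1.1]heptan-3-yl]acetate | O=C1[C@@H](CC(=O)OC)C(C)(C)[C@H]2C[C@@H]1C2(C)C | intermediate
4 | methyl 2-[(1S,3S)-2,2-dimethyl-6-oxo-3-(prop-1-en-2-yl)cyclohexyl]acetate | O=C1[C@@H](CC(=O)OC)C(C)(C)[C@H](C(C)=C)CC1 | intermediate
5 | methyl 2-[(1S)-2,2-dimethyl-6-oxocyclohexyl]acetate | O=C1[C@@H](CC(=O)OC)C(C)(C)CCC1 | intermediate
6 | methyl 2-[(1S)-2,2-dimethyl-6-methylidenecyclohexyl]acetate | C=C1CCCC(C)(C)[C@@H]1CC(=O)OC | intermediate
7 | 2-[(1S)-2,2-dimethyl-6-methylidenecyclohexyl]acetic acid | C=C1CCCC(C)(C)[C@@H]1CC(=O)O | intermediate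
8 | sclareolide lactol | OC1C[C@@H]2[C@@]3(C)CCCC(C)(C)[C@@H]3CC[C@@]2(C)O1 | intermediate
9 | (1R,2R,4aS,8aS)-1-(3-methoxyprop-2-en-1-yl)-2,5,5,8a-tetramethyldecahydronaphthalen-2-ol | COC=CC[C@@H]1[C@@]2(C)CCCC(C)(C)[C@@H]2CC[C@@]1(C)O | intermediate
10 | 8,13-epoxy-14,15,16-trinorlabdan-13-ol (δ-lactol) | OC1CC[C@@H]2[C@@]3(C)CCCC(C)(C)[C@@H]3CC[C@@]2(C)O1 | intermediate
11 | (1R,2R,4aS,8aS)-1-(3-hydroxy-4-methylpent-4-en-1-yl)-2,5,5,8a-tetramethyldecahydronaphthalen-2-ol | C=C(C)C(O)CC[C@@H]1[C@@]2(C)CCCC(C)(C)[C@@H]2CC[C@@]1(C)O | intermediate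
12 | allylic ester of 11 with 7 | C=C(C)C(OC(=O)C[C@@H]1C(=C)CCCC1(C)C)CC[C@@H]1[C@@]2(C)CCCC(C)(C)[C@@H]2CC[C@@]1(C)O | intermediate
13 | (E)-2-[(1S)-2,2-dimethyl-6-methylidenecyclohexyl]-7-[decalinyl]-4-methylhept-4-enoic acid | OC(=O)C([C@@H]1C(=C)CCCC1(C)C)C/C(C)=C/CC[C@@H]1[C@@]2(C)CCCC(C)(C)[C@@H]2CC[C@@]1(C)O | intermediate
14 | (+)-ambrein | C=C1CCCC(C)(C)[C@@H]1CC/C(C)=C/CC[C@@H]1[C@@]2(C)CCCC(C)(C)[C@@H]2CC[C@@]1(C)O | target

**Totals**
Total steps: 12. Longest linear sequence: 8 (steps 1–5, then 10–12).

**Steps most likely to fail, with fallbacks**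
- **Step 2 (cyclobutane opening to the isopropenyl ketone):** the risks are cation rearrangement, the wrong elimination regiochemistry, or α-epimerisation. Fallback: open to the tertiary carbinol (2-hydroxyprop-2-yl group) instead and excise it by alkoxyl-radical β-fragmentation (PhI(OAc)2/I2, hν, then Bu3SnH on the secondary iodide), replacing steps 2–3.
- **Step 1 (alkylation of the hindered enolate flanked by the new quaternary carbon):** Fallback: trap the cuprate enolate as its TMS enol ether, run a TiCl4-mediated Mukaiyama aldol with methyl glyoxylate, and remove the hydroxyl by Barton–McCombie deoxygenation.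
- **Step 12 (radical decarboxylation next to two alkenes):** the risks are homoallyl radical rearrangement and thiol–ene addition. Fallback: reduce the acid to the aldehyde and remove the carbon by stoichiometric Rh(I) decarbonylation (Tsuji–Wilkinson), a non-radical excision.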